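**Plan**

- Retrosynthesis: the exocyclic C=CH2 is traced back to a ring-alkene ester (reduction, then reductive 1,3-transposition), the acetate to an acetyl group (Baeyer–Villiger), and the ArOCH2 group to a formyl group. The acetyl and formyl carbons are then rejoined as one C(CH3)=CH bridge.
- Enabling feature: the ring carbon CMe2 is flanked by two cis-substituted CH carbons (C–OAc and C–CH2OAr). These three atoms are C5 and the two termini of a cyclopentadiene, so the target ring is the six-membered ring of a bicyclo[3.2.1]octa-2,6-diene. The two ring bonds from those CH carbons to the C(=CH2)–CH2–CH2 unit are cut together, giving 2,5,5-trimethylcyclopentadiene and a vinyldiazoacetate.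
- Forward: one rhodium-carbenoid [4+3] annulation builds the carbocycle (as a bicycle) with all twelve carbons of the terpenoid acetate in place. Ozonolysis opens the two-carbon bridge; Mitsunobu etherification, Baeyer–Villiger oxidation and unmasking of the methylene from the tert-butyl ester follow.
- Stereochemistry: both ring stereocentres are the bridgeheads of the bicycle. Their cis relation follows from the bridged ring, their absolute configuration from the chiral dirhodium catalyst; the C–O centre passes through the Baeyer–Villiger step with retention.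

Key step: step 3

Assumption: step 3 is run with whichever enantiomer of Rh2(DOSP)4, dirhodium tetrakis[N-(4-dodecylbenzenesulfonyl)prolinate], proves to deliver 7 as drawn.

**Route**

Step 1
Reactants: 1 enone 4,4-dimethylcyclopent-2-en-1-one
Product: 3 diene 2,5,5-trimethylcyclopenta-1,3-diene, via tertiary allylic alcohol 2 (not isolated)
Conditions: MeLi, Et2O, −78 to 0 °C; aq. NH4Cl; then TsOH·H2O (cat.), pentane, rt
Reagents that add atoms: methyllithium, C[Li]
Why: 1,2-addition of the organolithium to the enone, then acid-catalysed dehydration (E1) of the tertiary allylic alcohol; the quaternary carbon has no hydrogen, so the endocyclic diene should form and cannot undergo 1,5-hydrogen shifts.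

Step 2
Reactants: 4 tert-butyl but-3-enoate
Product: 5 tert-butyl 2-diazobut-3-enoate
Conditions: p-ABSA, DBU, MeCN, 0 °C
Reagents that add atoms: 4-acetamidobenzenesulfonyl azide (p-ABSA), CC(=O)Nc1ccc(cc1)S(=O)(=O)N=[N+]=[N-]
Why: Regitz diazo transfer onto the doubly activated (allylic, α-ester) CH2; 5 is used at once and kept cold because terminally unsubstituted vinyldiazoacetates electrocyclise to pyrazoles.

Step 3
Reactants: 3 diene 2,5,5-trimethylcyclopenta-1,3-diene; 5 tert-butyl 2-diazobut-3-enoate
Product: 7 tert-butyl (1R,5S)-6,8,8-trimethylbicyclo[3.2.1]octa-2,6-diene-2-carboxylate, via cis-divinylcyclopropane 6 (not isolated)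
Conditions: Rh2(DOSP)4 (1 mol %, enantiomer as required for (1R,5S)-7), 3 (3 equiv), hexanes, −78 °C to rt (slow addition of 5); then 50 °C
Reagents that add atoms: none
Why: The dirhodium carbenoid from 5 transfers its carbene carbon to the methyl-free C3=C4 bond of 3 (bonding first at C4) to give cis-divinylcyclopropane 6, and a [3,3]-sigmatropic (Cope) shift through a boat transition state then joins the vinyl CH2 to C1 of the diene, so both new ring bonds are in place in 7. The closest known reaction type is the enantioselective tandem cyclopropanation/Cope rearrangement (formal [4+3] cycloaddition) of vinyldiazoacetates with cyclopentadiene under dirhodium tetraprolinate catalysis. The three-membered ring closes by concerted, asynchronous [2+1] carbene transfer, and the seven-membered ring (which with the C5 bridge is the six-membered carbocycle of the target) closes by pericyclic ring expansion of the cis-divinylcyclopropane. The two new stereocentres are the bridgeheads C1 and C5 of 7: their relative configuration is forced by the bicycle, since both new bonds must lie on one face of the cyclopentene, and their absolute configuration is set in the carbene-transfer step by the chiral prolinate ligands (the diene has a mirror plane and offers no facial bias) and passed on stereospecifically by the Cope step. The step needs regioselectivity between the two diene double bonds, which the methyl group should secure (donor/acceptor carbenoids avoid trisubstituted alkenes, so the methyl ends on the bridge carbon next to the future C–O carbon), and chemoselectivity against allylic C–H insertion, which the quaternary C5 secures.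

Step 4
Reactants: 7 tert-butyl (1R,5S)-6,8,8-trimethylbicyclo[3.2.1]octa-2,6-diene-2-carboxylate
Product: 10 tert-butyl (4R,6R)-4-acetyl-6-(hydroxymethyl)-5,5-dimethylcyclohex-1-ene-1-carboxylate, via secondary ozonide 8 (not isolated), via keto aldehyde 9 (not isolated)
Conditions: O3, CH2Cl2, −78 °C; PPh3, −78 to 0 °C; then NaBH4, EtOH, −78 °C
Reagents that add atoms: ozone, [O-][O+]=O
Why: Ozonolysis should cleave the electron-rich trisubstituted bridge alkene and spare the acrylate-type alkene; chemoselective borohydride reduction at low temperature (aldehyde over hindered methyl ketone) then removes the formyl group before the allylic centre beside it can epimerise, and no new stereocentre is formed.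

Step 5
Reactants: 10 tert-butyl (4R,6R)-4-acetyl-6-(hydroxymethyl)-5,5-dimethylcyclohex-1-ene-1-carboxylate; 11 umbelliferone (7-hydroxy-2H-chromen-2-one)
Product: 12 tert-butyl (4R,6R)-4-acetyl-5,5-dimethyl-6-{[(2-oxo-2H-chromen-7-yl)oxy]methyl}cyclohex-1-ene-1-carboxylate
Conditions: PPh3, DIAD, THF, 0 to 40 °C
Reagents that add atoms: none
Why: Mitsunobu etherification of the only hydroxyl (primary) with an acidic phenol (pKa about 8); the stereocentres are not involved.

Step 6
Reactants: 12 tert-butyl (4R,6R)-4-acetyl-5,5-dimethyl-6-{[(2-oxo-2H-chromen-7-yl)oxy]methyl}cyclohex-1-ene-1-carboxylate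
Product: 13 tert-butyl (4R,6R)-4-(acetyloxy)-5,5-dimethyl-6-{[(2-oxo-2H-chromen-7-yl)oxy]methyl}cyclohex-1-ene-1-carboxylate
Conditions: m-CPBA, CH2Cl2, 0 °C to rt
Reagents that add atoms: 3-chloroperoxybenzoic acid (m-CPBA), OOC(=O)c1cccc(Cl)c1
Why: Baeyer–Villiger oxidation in which the secondary ring carbon migrates in preference to methyl with retention of configuration (as in the 20-oxo steroid to 17-acetate conversion); the acrylate and coumarin alkenes are electron-poor and should resist epoxidation.

Step 7
Reactants: 13 tert-butyl (4R,6R)-4-(acetyloxy)-5,5-dimethyl-6-{[(2-oxo-2H-chromen-7-yl)oxy]methyl}cyclohex-1-ene-1-carboxylate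
Product: 14 (4R,6R)-4-(acetyloxy)-5,5-dimethyl-6-{[(2-oxo-2H-chromen-7-yl)oxy]methyl}cyclohex-1-ene-1-carboxylic acid
Conditions: TFA, CH2Cl2, 0 °C to rt
Reagents that add atoms: none

Why: Acidolysis of the tert-butyl ester (E1 loss of isobutene) frees the acid without base, so the acetate, aryl ether and coumarin lactone should survive.

Step 8
Reactants: 14 (4R,6R)-4-(acetyloxy)-5,5-dimethyl-6-{[(2-oxo-2H-chromen-7-yl)oxy]methyl}cyclohex-1-ene-1-carboxylic acid
Product: 15 (1R,5S)-4-(hydroxymethyl)-6,6-dimethyl-5-{[(2-oxo-2H-chromen-7-yl)oxy]methyl}cyclohex-3-en-1-yl acetate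
Conditions: BH3·THF, THF, 0 °C; MeOH
Reagents that add atoms: none

Why: Chemoselective borane reduction of a carboxylic acid (via the acyloxyborane) to the allylic alcohol, which is far faster than reduction of the acetate or the lactone at 0 °C with controlled stoichiometry.

Step 9
Reactants: 15 (1R,5S)-4-(hydroxymethyl)-6,6-dimethyl-5-{[(2-oxo-2H-chromen-7-yl)oxy]methyl}cyclohex-3-en-1-yl acetate
Product: 18 target 7-{[(1S,3R)-3-(acetyloxy)-2,2-dimethyl-6-methylidenecyclohexyl]methoxy}-2H-chromen-2-one, via N-allyl sulfonylhydrazine 16 (not isolated), via allylic diazene 17 (not isolated)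
Conditions: 2-nitrobenzenesulfonylhydrazide (NBSH), PPh3, DEAD, THF, −30 °C; then rt
Reagents that add atoms: none

Why: Myers reductive allylic transposition: Mitsunobu N-alkylation of NBSH, loss of sulfinic acid to the monoalkyl diazene, and retro-ene loss of N2 deliver hydrogen to the ring CH and move the double bond to the exocyclic position under neutral conditions.

**Compound list**

1 | 4,4-dimethylcyclopent-2-en-1-one | CC1(C)CC(=O)C=C1 | starting material
2 | 1,4,4-trimethylcyclopent-2-en-1-ol (racemic) | CC1(O)C=CC(C)(C)C1 | intermediate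
3 | 2,5,5-trimethylcyclopenta-1,3-diene | CC1=CC(C)(C)C=C1 | intermediate
4 | tert-butyl but-3-enoate | C=CCC(=O)OC(C)(C)C | starting material
5 | tert-butyl 2-diazobut-3-enoate | C=CC(=[N+]=[N-])C(=O)OC(C)(C)C | intermediate
6 | tert-butyl (1S,5R,6S)-6-ethenyl-2,4,4-trimethylbicyclo[3.1.0]hex-2-ene-6-carboxylate (vinyl cis to the cyclopentene ring) | C=C[C@]1(C(=O)OC(C)(C)C)[C@@H]2C(C)=CC(C)(C)[C@@H]21 | intermediate
7 | tert-butyl (1R,5S)-6,8,8-trimethylbicyclo[3.2.1]octa-2,6-diene-2-carboxylate | CC(C)(C)OC(=O)C1=CC[C@H]2C(C)=C[C@@H]1C2(C)C | intermediate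
8 | secondary ozonide of 7 (1,2,4-trioxolane spanning former C6 and C7; epimers at these two acetal carbons) | CC(C)(C)OC(=O)C1=CC[C@H]2C3(C)OOC(O3)[C@@H]1C2(C)C | intermediate
9 | tert-butyl (4R,6R)-4-acetyl-6-formyl-5,5-dimethylcyclohex-1-ene-1-carboxylate | CC(C)(C)OC(=O)C1=CC[C@@H](C(C)=O)C(C)(C)[C@H]1C=O | intermediate
10 | tert-butyl (4R,6R)-4-acetyl-6-(hydroxymethyl)-5,5-dimethylcyclohex-1-ene-1-carboxylate | CC(C)(C)OC(=O)C1=CC[C@@H](C(C)=O)C(C)(C)[C@H]1CO | intermediate
11 | umbelliferone (7-hydroxy-2H-chromen-2-one) | Oc1ccc2ccc(=O)oc2c1 | starting material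
12 | tert-butyl (4R,6R)-4-acetyl-5,5-dimethyl-6-{[(2-oxo-2H-chromen-7-yl)oxy]methyl}cyclohex-1-ene-1-carboxylate | CC(C)(C)OC(=O)C1=CC[C@@H](C(C)=O)C(C)(C)[C@H]1COc1ccc2ccc(=O)oc2c1 | intermediate
13 | tert-butyl (4R,6R)-4-(acetyloxy)-5,5-dimethyl-6-{[(2-oxo-2H-chromen-7-yl)oxy]methyl}cyclohex-1-ene-1-carboxylate | CC(C)(C)OC(=O)C1=CC[C@@H](OC(C)=O)C(C)(C)[C@H]1COc1ccc2ccc(=O)oc2c1 | intermediate
14 | (4R,6R)-4-(acetyloxy)-5,5-dimethyl-6-{[(2-oxo-2H-chromen-7-yl)oxy]methyl}cyclohex-1-ene-1-carboxylic acid | OC(=O)C1=CC[C@@H](OC(C)=O)C(C)(C)[C@H]1COc1ccc2ccc(=O)oc2c1 | intermediate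
15 | (1R,5S)-4-(hydroxymethyl)-6,6-dimethyl-5-{[(2-oxo-2H-chromen-7-yl)oxy]methyl}cyclohex-3-en-1-yl acetate | OCC1=CC[C@@H](OC(C)=O)C(C)(C)[C@H]1COc1ccc2ccc(=O)oc2c1 | intermediate
16 | N-{[(4R,6S)-4-(acetyloxy)-5,5-dimethyl-6-{[(2-oxo-2H-chromen-7-yl)oxy]methyl}cyclohex-1-en-1-yl]methyl}-2-nitrobenzenesulfonohydrazide | NN(CC1=CC[C@@H](OC(C)=O)C(C)(C)[C@H]1COc1ccc2ccc(=O)oc2c1)S(=O)(=O)c1ccccc1[N+](=O)[O-] | intermediate
17 | {[(4R,6S)-4-(acetyloxy)-5,5-dimethyl-6-{[(2-oxo-2H-chromen-7-yl)oxy]methyl}cyclohex-1-en-1-yl]methyl}diazene | N=NCC1=CC[C@@H](OC(C)=O)C(C)(C)[C@H]1COc1ccc2ccc(=O)oc2c1 | intermediate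
18 | 7-{[(1S,3R)-3-(acetyloxy)-2,2-dimethyl-6-methylidenecyclohexyl]methoxy}-2H-chromen-2-one | C=C1CC[C@@H](OC(C)=O)C(C)(C)[C@H]1COc1ccc2ccc(=O)oc2c1 | target

**Step count**

Total steps: 9. Longest linear sequence: 8 steps (4 → 5 → 7 → 10 → 12 → 13 → 14 → 15 → 18).

**Steps most likely to fail**

Step 3. Carbene transfer may go to the methyl-bearing double bond (the electronically preferred terminus), which would place the methyl on the wrong bridge carbon. Approach next to the quaternary carbon may also be slow enough for pyrazole formation from 5 to compete, and the bulky ester may erode enantioselectivity. The fallback controls regiochemistry electronically with a silyl enol ether instead of sterically, and sets out from 1. α-Iodination (I2, pyridine) should give 2-iodo-4,4-dimethylcyclopent-2-en-1-one F1. Suzuki–Miyaura methylation (trimethylboroxine, Pd(PPh3)4, K2CO3) should give 2,4,4-trimethylcyclopent-2-en-1-one F2. Kinetic enolisation (LDA, then TBSCl) should give tert-butyldimethyl[(3,5,5-trimethylcyclopenta-1,3-dien-2-yl)oxy]silane F3. With 5 and Rh2(DOSP)4 of the appropriate hand, the carbenoid should now attack the nucleophilic β-carbon of the silyl enol ether, giving tert-butyl (1R,5R)-7-[(tert-butyldimethylsilyl)oxy]-6,8,8-trimethylbicyclo[3.2.1]octa-2,6-diene-2-carboxylate F4. Ozonolysis of its enol ether bridge should give (1R,5R)-5-acetyl-2-(tert-butoxycarbonyl)-6,6-dimethylcyclohex-2-ene-1-carboxylic acid F5. Baeyer–Villiger oxidation (m-CPBA) should give (1R,5R)-5-(acetyloxy)-2-(tert-butoxycarbonyl)-6,6-dimethylcyclohex-2-ene-1-carboxylic acid F6. Borane reduction of the free acid should give tert-butyl (4R,6R)-4-(acetyloxy)-6-(hydroxymethyl)-5,5-dimethylcyclohex-1-ene-1-carboxylate F7, and Mitsunobu etherification with 11 returns to the route at 13.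

Step 4. The formyl-bearing allylic centre of 9 may epimerise, or the ring double bond may move into conjugation, before hydride arrives; the methyl ketone may also be partly reduced. The fallback avoids both the free aldehyde and the chemoselective hydride step, and sets out from 7. Ozonolysis with exhaustive NaBH4 work-up should give tert-butyl (4R,6R)-4-(1-hydroxyethyl)-6-(hydroxymethyl)-5,5-dimethylcyclohex-1-ene-1-carboxylate F8 (carbinol epimers). Mitsunobu etherification with 11 at the primary hydroxyl should give tert-butyl (4R,6R)-4-(1-hydroxyethyl)-5,5-dimethyl-6-{[(2-oxo-2H-chromen-7-yl)oxy]methyl}cyclohex-1-ene-1-carboxylate F9, and Dess–Martin oxidation of the secondary alcohol returns to the route at 12.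

Step 5. Activation and displacement at the hindered primary carbinol (flanked by a quaternary carbon and a substituted alkene carbon) may be too slow, so that the azodicarboxylate-derived hydrazide is alkylated or the alcohol is recovered. The fallback forms the aryl–oxygen bond instead of the alkyl–oxygen bond, and sets out from 10 and 11. Triflation of 11 (Tf2O, pyridine) should give 2-oxo-2H-chromen-7-yl trifluoromethanesulfonate F10. Palladium-catalysed C–O cross-coupling of 10 with it (Pd2(dba)3, tBuBrettPhos, Cs2CO3, toluene, 90 °C; zerovalent palladium, oxidative addition to the aryl triflate, alkoxide exchange, reductive elimination) returns to the route at 12.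

Further compounds
F1 | step 3 | 2-iodo-4,4-dimethylcyclopent-2-en-1-one | O=C1CC(C)(C)C=C1I
F2 | step 3 | 2,4,4-trimethylcyclopent-2-en-1-one | CC1=CC(C)(C)CC1=O
F3 | step 3 | tert-butyldimethyl[(3,5,5-trimethylcyclopenta-1,3-dien-2-yl)oxy]silane | CC1=CC(C)(C)C=C1O[Si](C)(C)C(C)(C)C
F4 | step 3 | tert-butyl (1R,5R)-7-[(tert-butyldimethylsilyl)oxy]-6,8,8-trimethylbicyclo[3.2.1]octa-2,6-diene-2-carboxylate | CC(C)(C)OC(=O)C1=CC[C@H]2C(C)=C(O[Si](C)(C)C(C)(C)C)[C@@H]1C2(C)C
F5 | step 3 | (1R,5R)-5-acetyl-2-(tert-butoxycarbonyl)-6,6-dimethylcyclohex-2-ene-1-carboxylic acid | CC(C)(C)OC(=O)C1=CC[C@@H](C(C)=O)C(C)(C)[C@H]1C(O)=O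
F6 | step 3 | (1R,5R)-5-(acetyloxy)-2-(tert-butoxycarbonyl)-6,6-dimethylcyclohex-2-ene-1-carboxylic acid | CC(C)(C)OC(=O)C1=CC[C@@H](OC(C)=O)C(C)(C)[C@H]1C(O)=O
F7 | step 3 | tert-butyl (4R,6R)-4-(acetyloxy)-6-(hydroxymethyl)-5,5-dimethylcyclohex-1-ene-1-carboxylate | CC(C)(C)OC(=O)C1=CC[C@@H](OC(C)=O)C(C)(C)[C@H]1CO
F8 | step 4 | tert-butyl (4R,6R)-4-(1-hydroxyethyl)-6-(hydroxymethyl)-5,5-dimethylcyclohex-1-ene-1-carboxylate | CC(C)(C)OC(=O)C1=CC[C@@H](C(C)O)C(C)(C)[C@H]1CO
F9 | step 4 | tert-butyl (4R,6R)-4-(1-hydroxyethyl)-5,5-dimethyl-6-{[(2-oxo-2H-chromen-7-yl)oxy]methyl}cyclohex-1-ene-1-carboxylate | CC(C)(C)OC(=O)C1=CC[C@@H](C(C)O)C(C)(C)[C@H]1COc1ccc2ccc(=O)oc2c1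
F10 | step 5 | 2-oxo-2H-chromen-7-yl trifluoromethanesulfonate | O=c1ccc2ccc(OS(=O)(=O)C(F)(F)F)cc2o1
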